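Early in the alder run the substrate loses the same fraction per hour as c_substrate falls: the first reading gives a rate constant of 0.0731 h⁻¹ and the second 0.0731 h⁻¹, with 16.1% of the substrate left. A constant fraction per hour means order one in substrate, so a first-order constant does not depend on the charge.

| setting | alder | larch | flask |
|---|---|---|---|
| substrate | 1 M | 0.50 M | 1.0 M |
| reagent | 1.2 M | 1.2 M | 1.20 M |
| temperature | 70 °C | 76 °C | 70 °C |
| remark | the very flask that is asked about, followed so far | run made earlier |  |
| time |  |  | 8.0 d |

- alder (time / h: target / %, substrate / %): 15.0: 6.6, 33.4; 25.0: 16.4, 16.1; 40.0: 22.9, 6.4; 72.0: 28.1, 4.7; 120: 30.4, 0.4; 192: 30.8, 0.2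
- larch (time / h: target / %, substrate / %): 1.00: 2.1, 85.5; 1.50: 1.0, 80.4; 2.50: 0.2, 68.6; 4.00: 3.3, 55.4; 8.00: 10.0, 32.0; 12.0: 14.8, 16.6

(each reading ± 1 percentage point)

- target, in percent of the substrate first charged, at 8.0 d
- what to do for the largest gain in target; "none" if nothing gains more than 2 percentage points (grey / teal / ochre / none)
- target present, with what was taken out counted in, in percent of the substrate first charged, after grey
- target present, with what was taken out counted in, in percent of the substrate first charged, after teal

- grey: change nothing and wait 2.5 d more
- teal: at 8.0 d take out 90% of the target then present, then wait 2.5 d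
- ochre: at 8.0 d raise the temperature by 20 K, then wait 2.5 d

- removed target is counted in

The larch run behaves likewise, with 0.150 h⁻¹ at its last reading, about twice the alder value. A first-order constant does not depend on the charge, so the difference is read as temperature, the other setting that differs between the two runs. It gives an apparent activation energy of 119 kJ mol⁻¹.

From this comes the clock factor (the usual acceleration factor), the number of hours at 70 °C that one hour at the hotter temperature is worth. Assuming that slow steps share this energy, ochre gives 9.93.

In the alder run, target and substrate leave 69.0% of the charge unread at 192 h. Target still drifts by 0.4 percentage points over its last interval, less than the scatter of one reading. My own reckoning extends that drift: 0.33 points for grey, hence 31.1%, and I take teal as equal. The clock factor turns this into 3.3 points for ochre, above the margin, so I choose ochre, though on a weak drift.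

The forecast differs on that choice. It gives 30.8% (29.8% to 32%) now, 31% after grey, 31.2% after teal, and best none: “Heating likewise has nothing left to convert.”

The flask gives 31.6% now and 33.1% after both grey and teal, each a gain of 1.5 points. Best is ochre, with 12 points.

    intermediate A → side product (k = 0.0230 h⁻¹, Ea = 110 kJ mol⁻¹)
    substrate ⇌ intermediate B (K = 25.0, k = 0.0440 h⁻¹, Ea = 126 kJ mol⁻¹, ΔH = 7.00 kJ mol⁻¹)
    reagent ⇌ dormant form (K = 0.490, k = 0.00670 h⁻¹, Ea = 109 kJ mol⁻¹, ΔH = 10.0 kJ mol⁻¹)
    intermediate A → target (k = 0.0550 h⁻¹, Ea = 102 kJ mol⁻¹)
    substrate → intermediate A (k = 0.0280 h⁻¹, Ea = 123 kJ mol⁻¹)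
    (constants at 70 °C)

In this flask the forward step into intermediate B alone uses substrate 1.6 times as fast as the step into intermediate A, with half-lives of 16 h against 25 h at 8.06 h. At 192 h intermediate B holds 53.4% of the charge, more than the target's 31.6%. Multiplied by the clock factor, grey's gain gives an estimate of 15 points for ochre, against the 12 points that ochre brings. A neighbouring flask with the same charge, kept at 45 °C, counts its 192 h as 7.26 h at 70 °C, for which the first-order reckoning gives 58.8% substrate; that flask holds 64.2%.

The readings are simulated on assumed constants, and the scatter is random.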